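In 2.0 h each molecule of free monomer in this flask, charged with 44 mM of initiator, has had its chance at a fork: it can become uncatalysed product or monomer in chains. We reckon the odds from two earlier runs.

in all of them: free monomer 2.2 M
- Wednesday's: transfer agent 0.022 M; initiator 62 mM; run made earlier
- Tuesday's: transfer agent 0.022 M; initiator 97 mM; run made earlier
- flask: transfer agent 0.0220 M; initiator 44 mM; time 2.0 h

| run | time / min | monomer in chains / % | free monomer / % |
|---|---|---|---|
| Wednesday's | 10.0 | 1.9 | 90.8 |
| Wednesday's | 30.0 | 6.9 | 72.6 |
| Wednesday's | 60.0 | 15.4 | 49.8 |
| Wednesday's | 80.0 | 20.7 | 38.3 |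
| Wednesday's | 120 | 28.7 | 21.4 |
| Tuesday's | 10.0 | 2.1 | 90.5 |
| Tuesday's | 20.0 | 6.2 | 79.9 |
| Tuesday's | 30.0 | 9.6 | 70.0 |
| Tuesday's | 60.0 | 22.1 | 44.1 |
| Tuesday's | 120 | 41.1 | 13.2 |

(each reading ± 0.3 percentage points)



- concentration of monomer in chains at 2.0 h, in M
- concentration of free monomer at 2.0 h, in M
- concentration of uncatalysed product at 2.0 h, in M

1. We take the gap in Wednesday's balance at 120 min as uncatalysed product and weigh each interval by the free monomer present, which makes the run worth 65.0 min of full charge. Dividing gives 0.00768 /min, the leak: the chance per minute that a molecule of free monomer becomes uncatalysed product.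

2. Tuesday's run, with 97 mM of initiator against Wednesday's 62 mM, gives 0.00764 /min, so we carry the leak unchanged to this flask, where it contributes 0.921 to the logarithmic loss of free monomer.

3. Wednesday's logarithmic loss exceeds the leak's share by 0.620, which we assign to the chain route. Scaling that in proportion to initiator gives 0.440 for this flask, leaving 25.6% free monomer.

4. If free monomer falls exponentially, the leak makes 50.3% uncatalysed product in this flask, and chains hold the remaining 24.1%.

5. The weak link is the proportion: it predicts 0.970 for Tuesday, whose reading gives 1.10. The two runs therefore imply a power of 1.29, although this flask's charge lies outside them. Its chain term becomes 0.399, and we commit to 26.7% free monomer, 51.1% uncatalysed product and 22.2% in chains.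

The forecast, made “though the mechanism is unproven”, reads 0.44 M in chains, 0.58 M free and 1.18 M uncatalysed, so it puts more into uncatalysed product and less into chains than our 1.13 M and 0.487 M.

The flask holds 0.591 M of free monomer at 2.0 h. Its uncatalysed product stands at 1.18 M. Its monomer in chains stands at 0.432 M.

    initiator → spent initiator (k = 7.20 × 10⁻⁸ /s)
    living end + transfer agent → dead chain (kL = 0.0690 /M/s)
    2 initiator ⇌ resting dimer, settled at all times (K = 9.60 /M)
    free monomer → uncatalysed product (k = 1.30 × 10⁻⁴ /s)
    free monomer + initiator → living end + monomer in chains (k = 2.00 × 10⁻⁴ /M/s)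
    free monomer + living end → monomer in chains + living end, rate k6*[living end]*[free monomer] (k = 0.00630 /M/s)

At 2.00 h, this flask's free monomer was going to uncatalysed product 1.9 times as fast as into chains, a selectivity factor above unity. Applied to the 27% of free monomer left in this flask, the leak gives 51.4% uncatalysed product, where the flask holds 53.5%. Applied to the neighbour charged with 1.3 M of free monomer, which keeps 31.6% at the same time, it gives 54.7%, and that neighbour holds 56.1%.

(All runs come from a simulation for an exercise; scatter was added.)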